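Assumption: the SMILES is taken literally – a cis-fused (1R,2S,4aS,6R,8aS)-decalin with H-2 trans to H-4a, carrying an L-threonine-derived (5S, 1'R) tetramic acid, drawn as one tautomer of the 3-acyl-pyrrolidine-2,4-dione.

## Retrosynthetic overview

1. The tetramic acid is made last: target ⇒ desilylation and Lacey–Dieckmann closure of β-keto amide 28 ⇒ decalin β-keto thioester 20 + O-silyl L-threonine methyl ester 27.
2. 27 ⇒ ketoreductase dynamic kinetic resolution of racemising methyl 2-(Boc-amino)-3-oxobutanoate 24, made from methyl acetoacetate.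
3. 20 ⇒ aldehyde 18 ⇒ intramolecular Diels–Alder reaction of pentaenal 17. Rings A and B form together; the (8Z)-diene enforces cis fusion and H-2 trans to H-4a.
4. 17 ⇒ Z-selective Wittig reaction of phosphonium salt 9 with octatrienal 13 (from sorbaldehyde).
5. 9 ⇒ (R)-citronellol ⇒ geraniol by Ru–BINAP asymmetric hydrogenation (first stereocentre). Ring order: decalin (both rings at once), then the pyrrolidine-2,4-dione.

## Route

Step 1
Reactants: 1 geraniol
Product: 2 (3R)-3,7-dimethyloct-6-en-1-ol ((R)-citronellol)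
Conditions: H2 (100 atm), Ru(OAc)2[(S)-BINAP] (0.2 mol %), MeOH/H2O 95:5, 20 °C
Reagents that add atoms: none
Why: Noyori asymmetric hydrogenation; the hydroxyl-directed Ru–BINAP catalyst reduces only the allylic 2,3-alkene from one enantioface and sets the (R)-methyl stereocentre (about 96–98% ee expected), leaving the remote trisubstituted alkene intact.

Step 2
Reactants: 2 (R)-citronellol
Product: 3 (6R)-8-bromo-2,6-dimethyloct-2-ene ((R)-citronellyl bromide)
Conditions: CBr4, PPh3, CH2Cl2, 0 °C → rt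
Reagents that add atoms: carbon tetrabromide BrC(Br)(Br)Br
Why: Appel reaction; SN2 displacement of the activated primary alkoxyphosphonium by bromide, with the remote stereocentre untouched.

Step 3
Reactants: 3 (R)-citronellyl bromide
Product: 5 (4R)-6-bromo-4-methylhexanal, via secondary ozonide 4 (not isolated)
Conditions: O3, CH2Cl2, −78 °C; then Me2S, −78 °C → rt
Reagents that add atoms: ozone [O-][O+]=O
Why: Ozonolysis (Criegee mechanism) of the only alkene with reductive work-up gives the aldehyde that becomes C8a; the primary bromide is inert.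

Step 4
Reactants: 5 bromo aldehyde
Product: 6 ethyl (2E,6R)-8-bromo-2,6-dimethyloct-2-enoate
Conditions: Ph3P=C(CH3)CO2Et, CH2Cl2, 40 °C
Reagents that add atoms: ethyl 2-(triphenylphosphoranylidene)propanoate CCOC(=O)C(C)=P(c1ccccc1)(c1ccccc1)c1ccccc1
Why: Wittig reaction of a stabilised ylide, under thermodynamic control of the oxaphosphetane, gives the (E)-2-methyl enoate (E:Z at least 95:5 expected), the future dienophile geometry.

Step 5
Reactants: 6 bromo enoate
Product: 7 (2E,6R)-8-bromo-2,6-dimethyloct-2-en-1-ol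
Conditions: iBu2AlH (2.2 equiv), CH2Cl2, −78 °C; aq. potassium sodium tartrate
Reagents that add atoms: none
Why: 1,2-reduction of the conjugated ester by the aluminium hydride gives the allylic alcohol; the alkyl bromide does not react at −78 °C.

Step 6
Reactants: 7 bromo allylic alcohol
Product: 8 {[(2E,6R)-8-bromo-2,6-dimethyloct-2-en-1-yl]oxy}(tert-butyl)diphenylsilane
Conditions: TBDPSCl, imidazole, DMF, rt
Reagents that add atoms: tert-butyl(chloro)diphenylsilane CC(C)(C)[Si](Cl)(c1ccccc1)c1ccccc1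
Why: Imidazole-promoted silylation; the robust silyl ether masks the future enal through salt formation and the ylide step.

Step 7
Reactants: 8 bromo silyl ether
Product: 9 [(3R,6E)-8-[(tert-butyldiphenylsilyl)oxy]-3,7-dimethyloct-6-en-1-yl]triphenylphosphonium bromide
Conditions: PPh3, MeCN, reflux, 48 h
Reagents that add atoms: triphenylphosphine c1ccc(cc1)P(c1ccccc1)c1ccccc1
Why: SN2 quaternisation of PPh3 by the unhindered primary bromide gives the Wittig salt.

Step 8
Reactants: 10 sorbaldehyde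
Product: 11 ethyl (2E,4E,6E)-octa-2,4,6-trienoate
Conditions: (EtO)2P(O)CH2CO2Et, NaH, THF, 0 °C → rt
Reagents that add atoms: triethyl phosphonoacetate CCOC(=O)CP(=O)(OCC)OCC
Why: Horner–Wadsworth–Emmons olefination of the dienal is E-selective and extends the polyene by two carbons.

Step 9
Reactants: 11 trienoate
Product: 12 (2E,4E,6E)-octa-2,4,6-trien-1-ol
Conditions: iBu2AlH (2.2 equiv), CH2Cl2, −78 °C
Reagents that add atoms: none
Why: 1,2-reduction of the conjugated ester by the aluminium hydride, without touching the triene.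

Step 10
Reactants: 12 trienol
Product: 13 (2E,4E,6E)-octa-2,4,6-trienal
Conditions: MnO2, CH2Cl2, rt, dark
Reagents that add atoms: none
Why: MnO2 oxidation is selective for allylic alcohols and keeps the all-E geometry.

Step 11
Reactants: 9 phosphonium bromide; 13 octatrienal
Product: 15 tert-butyl{[(2E,6R,8Z,10E,12E,14E)-2,6-dimethylhexadeca-2,8,10,12,14-pentaen-1-yl]oxy}diphenylsilane, via phosphonium ylide 14 (not isolated)
Conditions: NaN(SiMe3)2 (0.98 equiv), THF, −78 °C; then 13, −78 → −20 °C, dark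
Reagents that add atoms: none
Why: Lithium-free Wittig reaction of a non-stabilised ylide with an enal goes through the kinetic cis-oxaphosphetane and gives the new C8=C9 bond Z (about 92:8 or better expected), while the three E alkenes of 13 are carried over unchanged.

Step 12
Reactants: 15 tetraene silyl ether
Product: 16 (2E,6R,8Z,10E,12E,14E)-2,6-dimethylhexadeca-2,8,10,12,14-pentaen-1-ol
Conditions: Bu4NF, THF, 0 °C → rt, BHT, dark
Reagents that add atoms: none
Why: Fluoride-driven Si–O cleavage under neutral conditions that do not isomerise the (Z,E,E,E)-tetraene.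

Step 13
Reactants: 16 pentaenol
Product: 17 (2E,6R,8Z,10E,12E,14E)-2,6-dimethylhexadeca-2,8,10,12,14-pentaenal
Conditions: MnO2, CH2Cl2, rt, dark; used at once
Reagents that add atoms: none
Why: Allylic oxidation with MnO2 gives the (E)-2-methyl enal dienophile without acid or heat.

Step 14
Reactants: 17 pentaenal
Product: 18 (1R,2S,4aS,6R,8aS)-1,6-dimethyl-2-[(1E,3E)-penta-1,3-dien-1-yl]-1,2,4a,5,6,7,8,8a-octahydronaphthalene-1-carbaldehyde
Conditions: Me2AlCl (1.1 equiv), CH2Cl2, −78 → −20 °C; 1 M HCl quench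
Reagents that add atoms: none
Why: Lewis-acid-promoted intramolecular Diels–Alder reaction. A tether on the (Z)-terminus of the diene can only reach the cis-fused transition state, so the suprafacial addition of the (E)-dienophile places the dienyl group, H-4a, H-8a and the formyl group on one face (C1, C2, C4a, C8a). The chair-like tether with the C6 methyl equatorial selects the diene face and so the absolute configuration; minor isomers are removed by chromatography.

Step 15
Reactants: 18 decalin aldehyde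
Product: 19 S-tert-butyl 3-[(1R,2S,4aS,6R,8aS)-1,6-dimethyl-2-[(1E,3E)-penta-1,3-dien-1-yl]-1,2,4a,5,6,7,8,8a-octahydronaphthalen-1-yl]-3-hydroxypropanethioate (both carbinol epimers)
Conditions: LiN(iPr)2, CH3C(O)SC(CH3)3, THF, −78 °C; then 18, −78 → −40 °C
Reagents that add atoms: S-tert-butyl thioacetate CC(=O)SC(C)(C)C
Why: Aldol addition of the thioester lithium enolate to the non-enolisable neopentyl aldehyde; the new carbinol centre is removed in the next step, so its configuration does not matter.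

Step 16
Reactants: 19 β-hydroxy thioester
Product: 20 S-tert-butyl 3-[(1R,2S,4aS,6R,8aS)-1,6-dimethyl-2-[(1E,3E)-penta-1,3-dien-1-yl]-1,2,4a,5,6,7,8,8a-octahydronaphthalen-1-yl]-3-oxopropanethioate
Conditions: Dess–Martin periodinane, CH2Cl2, 0 °C → rt
Reagents that add atoms: none
Why: Dess–Martin oxidation of the secondary alcohol gives the β-keto thioester under mild conditions that spare the diene and the ring alkene.

Step 17
Reactants: 21 methyl acetoacetate
Product: 22 methyl 2-(hydroxyimino)-3-oxobutanoate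
Conditions: NaNO2, AcOH/H2O, 0 °C → rt
Reagents that add atoms: sodium nitrite [Na+].[O-]N=O
Why: Nitrosation of the active methylene followed by tautomerisation gives the oxime, introducing the nitrogen at C2.

Step 18
Reactants: 22 oxime
Product: 24 methyl 2-[(tert-butoxycarbonyl)amino]-3-oxobutanoate (racemic), via methyl 2-amino-3-oxobutanoate 23 (not isolated)
Conditions: H2 (3 atm), Pd/C, Boc2O, MeOH, rt
Reagents that add atoms: di-tert-butyl dicarbonate CC(C)(C)OC(=O)OC(=O)OC(C)(C)C
Why: Catalytic hydrogenation of the oxime with in-situ carbamate formation traps the α-amino ketone before it can self-condense.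

Step 19
Reactants: 24 racemic Boc-amino keto ester
Product: 25 methyl (2S,3R)-2-[(tert-butoxycarbonyl)amino]-3-hydroxybutanoate (Boc-L-threonine methyl ester)
Conditions: ketoreductase (NADPH-dependent, panel-selected for the syn-(2S,3R) product), NADP+ (cat.), iPrOH (10% v/v), KH2PO4/K2HPO4 buffer pH 7.0, 30 °C
Reagents that add atoms: none
Why: Ketoreductase-catalysed dynamic reductive kinetic resolution; the α-centre of 24 racemises through its enol while the enzyme reduces only the (2S)-ketone from one carbonyl face, so both stereocentres (2S,3R) are set in one step, with isopropanol recycling the cofactor.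

Step 20
Reactants: 25 Boc-L-threonine methyl ester
Product: 26 methyl (2S,3R)-2-amino-3-hydroxybutanoate hydrochloride (L-threonine methyl ester hydrochloride)
Conditions: HCl (4 M in 1,4-dioxane), 0 °C → rt
Reagents that add atoms: hydrogen chloride Cl
Why: Acidolysis of the tert-butyl carbamate (loss of isobutene and CO2) without touching the ester or either stereocentre.

Step 21
Reactants: 26 L-threonine methyl ester hydrochloride
Product: 27 methyl (2S,3R)-2-amino-3-[(tert-butyldimethylsilyl)oxy]butanoate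
Conditions: TBSCl, imidazole, DMF, rt; aq. NaHCO3 work-up
Reagents that add atoms: tert-butyl(chloro)dimethylsilane CC(C)(C)[Si](C)(C)Cl
Why: O-silylation of the secondary alcohol; any N-silyl amine hydrolyses on work-up, leaving the free amine for the coupling.

Step 22
Reactants: 20 decalin β-keto thioester; 27 O-silyl threonine ester
Product: 28 methyl (2S,3R)-3-[(tert-butyldimethylsilyl)oxy]-2-{3-[(1R,2S,4aS,6R,8aS)-1,6-dimethyl-2-[(1E,3E)-penta-1,3-dien-1-yl]-1,2,4a,5,6,7,8,8a-octahydronaphthalen-1-yl]-3-oxopropanamido}butanoate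
Conditions: AgOCOCF3 (1.5 equiv), Et3N, THF, 0 °C → rt, dark
Reagents that add atoms: none
Why: Thiophilic silver activation of the thioester allows aminolysis at low temperature, giving the β-keto amide without epimerising the amino ester.

Step 23
Reactants: 28 β-keto amide
Product: 29 (5S)-5-[(1R)-1-[(tert-butyldimethylsilyl)oxy]ethyl]-3-{[(1R,2S,4aS,6R,8aS)-1,6-dimethyl-2-[(1E,3E)-penta-1,3-dien-1-yl]-1,2,4a,5,6,7,8,8a-octahydronaphthalen-1-yl]carbonyl}-4-hydroxy-1,5-dihydro-2H-pyrrol-2-one
Conditions: KOtBu (2.2 equiv), tBuOH/THF, rt, 20 min; then 1 M HCl to pH 3 at 0 °C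
Reagents that add atoms: none
Why: Lacey–Dieckmann cyclisation; the β-keto amide enolate acylates on the methyl ester to close the pyrrolidine-2,4-dione, and the hindered base with short contact time keeps C5 and the silyl ether intact.

Step 24
Reactants: 29 silyl-protected tetramic acid
Product: 30 (5S)-3-{[(1R,2S,4aS,6R,8aS)-1,6-dimethyl-2-[(1E,3E)-penta-1,3-dien-1-yl]-1,2,4a,5,6,7,8,8a-octahydronaphthalen-1-yl]carbonyl}-4-hydroxy-5-[(1R)-1-hydroxyethyl]-1,5-dihydro-2H-pyrrol-2-one (target)
Conditions: HF·pyridine, THF/pyridine, 0 °C → rt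
Reagents that add atoms: none
Why: Fluoride-mediated cleavage of the secondary silyl ether under buffered conditions that leave the diene, the acyl tetramic acid and all stereocentres unchanged.

## Compound list

1 | geraniol, (2E)-3,7-dimethylocta-2,6-dien-1-ol | CC(C)=CCC/C(C)=C/CO | starting material
2 | (3R)-3,7-dimethyloct-6-en-1-ol, (R)-citronellol | C[C@@H](CCO)CCC=C(C)C | intermediate
3 | (6R)-8-bromo-2,6-dimethyloct-2-ene | C[C@@H](CCBr)CCC=C(C)C | intermediate
4 | 3-[(3R)-5-bromo-3-methylpentyl]-5,5-dimethyl-1,2,4-trioxolane (secondary ozonide, epimers at the ring carbon) | C[C@@H](CCBr)CCC1OOC(C)(C)O1 | intermediate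
5 | (4R)-6-bromo-4-methylhexanal | C[C@@H](CCBr)CCC=O | intermediate
6 | ethyl (2E,6R)-8-bromo-2,6-dimethyloct-2-enoate | CCOC(=O)/C(C)=C/CC[C@@H](C)CCBr | intermediate
7 | (2E,6R)-8-bromo-2,6-dimethyloct-2-en-1-ol | OC/C(C)=C/CC[C@@H](C)CCBr | intermediate
8 | {[(2E,6R)-8-bromo-2,6-dimethyloct-2-en-1-yl]oxy}(tert-butyl)diphenylsilane | CC(C)(C)[Si](OC/C(C)=C/CC[C@@H](C)CCBr)(c1ccccc1)c1ccccc1 | intermediate
9 | [(3R,6E)-8-[(tert-butyldiphenylsilyl)oxy]-3,7-dimethyloct-6-en-1-yl]triphenylphosphonium bromide | CC(C)(C)[Si](OC/C(C)=C/CC[C@@H](C)CC[P+](c1ccccc1)(c1ccccc1)c1ccccc1)(c1ccccc1)c1ccccc1.[Br-] | intermediate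
10 | sorbaldehyde, (2E,4E)-hexa-2,4-dienal | C/C=C/C=C/C=O | starting material
11 | ethyl (2E,4E,6E)-octa-2,4,6-trienoate | C/C=C/C=C/C=C/C(=O)OCC | intermediate
12 | (2E,4E,6E)-octa-2,4,6-trien-1-ol | C/C=C/C=C/C=C/CO | intermediate
13 | (2E,4E,6E)-octa-2,4,6-trienal | C/C=C/C=C/C=C/C=O | intermediate
14 | [(3R,6E)-8-[(tert-butyldiphenylsilyl)oxy]-3,7-dimethyloct-6-en-1-ylidene]triphenylphosphorane (ylide) | CC(C)(C)[Si](OC/C(C)=C/CC[C@@H](C)CC=P(c1ccccc1)(c1ccccc1)c1ccccc1)(c1ccccc1)c1ccccc1 | intermediate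
15 | tert-butyl{[(2E,6R,8Z,10E,12E,14E)-2,6-dimethylhexadeca-2,8,10,12,14-pentaen-1-yl]oxy}diphenylsilane | CC(C)(C)[Si](OC/C(C)=C/CC[C@@H](C)C/C=C\C=C\C=C\C=C\C)(c1ccccc1)c1ccccc1 | intermediate
16 | (2E,6R,8Z,10E,12E,14E)-2,6-dimethylhexadeca-2,8,10,12,14-pentaen-1-ol | OC/C(C)=C/CC[C@@H](C)C/C=C\C=C\C=C\C=C\C | intermediate
17 | (2E,6R,8Z,10E,12E,14E)-2,6-dimethylhexadeca-2,8,10,12,14-pentaenal | O=C/C(C)=C/CC[C@@H](C)C/C=C\C=C\C=C\C=C\C | intermediate
18 | (1R,2S,4aS,6R,8aS)-1,6-dimethyl-2-[(1E,3E)-penta-1,3-dien-1-yl]-1,2,4a,5,6,7,8,8a-octahydronaphthalene-1-carbaldehyde | C/C=C/C=C/[C@H]1C=C[C@@H]2C[C@H](C)CC[C@@H]2[C@@]1(C)C=O | intermediate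
19 | S-tert-butyl 3-[(1R,2S,4aS,6R,8aS)-1,6-dimethyl-2-[(1E,3E)-penta-1,3-dien-1-yl]-1,2,4a,5,6,7,8,8a-octahydronaphthalen-1-yl]-3-hydroxypropanethioate (carbinol epimers) | C/C=C/C=C/[C@H]1C=C[C@@H]2C[C@H](C)CC[C@@H]2[C@@]1(C)C(O)CC(=O)SC(C)(C)C | intermediate
20 | S-tert-butyl 3-[(1R,2S,4aS,6R,8aS)-1,6-dimethyl-2-[(1E,3E)-penta-1,3-dien-1-yl]-1,2,4a,5,6,7,8,8a-octahydronaphthalen-1-yl]-3-oxopropanethioate | C/C=C/C=C/[C@H]1C=C[C@@H]2C[C@H](C)CC[C@@H]2[C@@]1(C)C(=O)CC(=O)SC(C)(C)C | intermediate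
21 | methyl acetoacetate, methyl 3-oxobutanoate | CC(=O)CC(=O)OC | starting material
22 | methyl 2-(hydroxyimino)-3-oxobutanoate | CC(=O)C(=NO)C(=O)OC | intermediate
23 | methyl 2-amino-3-oxobutanoate (racemic) | CC(=O)C(N)C(=O)OC | intermediate
24 | methyl 2-[(tert-butoxycarbonyl)amino]-3-oxobutanoate (racemic, configurationally labile) | CC(=O)C(NC(=O)OC(C)(C)C)C(=O)OC | intermediate
25 | methyl (2S,3R)-2-[(tert-butoxycarbonyl)amino]-3-hydroxybutanoate | C[C@@H](O)[C@H](NC(=O)OC(C)(C)C)C(=O)OC | intermediate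
26 | methyl (2S,3R)-2-amino-3-hydroxybutanoate hydrochloride | C[C@@H](O)[C@H]([NH3+])C(=O)OC.[Cl-] | intermediate
27 | methyl (2S,3R)-2-amino-3-[(tert-butyldimethylsilyl)oxy]butanoate | C[C@@H](O[Si](C)(C)C(C)(C)C)[C@H](N)C(=O)OC | intermediate
28 | methyl (2S,3R)-3-[(tert-butyldimethylsilyl)oxy]-2-{3-[(1R,2S,4aS,6R,8aS)-1,6-dimethyl-2-[(1E,3E)-penta-1,3-dien-1-yl]-1,2,4a,5,6,7,8,8a-octahydronaphthalen-1-yl]-3-oxopropanamido}butanoate | C/C=C/C=C/[C@H]1C=C[C@@H]2C[C@H](C)CC[C@@H]2[C@@]1(C)C(=O)CC(=O)N[C@@H]([C@@H](C)O[Si](C)(C)C(C)(C)C)C(=O)OC | intermediate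
29 | (5S)-5-[(1R)-1-[(tert-butyldimethylsilyl)oxy]ethyl]-3-{[(1R,2S,4aS,6R,8aS)-1,6-dimethyl-2-[(1E,3E)-penta-1,3-dien-1-yl]-1,2,4a,5,6,7,8,8a-octahydronaphthalen-1-yl]carbonyl}-4-hydroxy-1,5-dihydro-2H-pyrrol-2-one | C/C=C/C=C/[C@H]1C=C[C@@H]2C[C@H](C)CC[C@@H]2[C@@]1(C)C(=O)C1=C(O)[C@H]([C@@H](C)O[Si](C)(C)C(C)(C)C)NC1=O | intermediate
30 | (5S)-3-{[(1R,2S,4aS,6R,8aS)-1,6-dimethyl-2-[(1E,3E)-penta-1,3-dien-1-yl]-1,2,4a,5,6,7,8,8a-octahydronaphthalen-1-yl]carbonyl}-4-hydroxy-5-[(1R)-1-hydroxyethyl]-1,5-dihydro-2H-pyrrol-2-one | C/C=C/C=C/[C@H]1C=C[C@@H]2C[C@H](C)CC[C@@H]2[C@@]1(C)C(=O)C1=C(O)[C@H]([C@@H](C)O)NC1=O | target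

## Step count and risks

Total step count: 24. Longest linear sequence: 16 steps (geraniol 1 → target 30 through steps 1–7, 11–16 and 22–24).

Steps most likely to fail:

Step 11 (Z-selective Wittig reaction). The ylide may give an E/Z mixture at C8=C9, and the tetraene is sensitive to light and acid. The fallback sets out from bromide 8 (with sorbaldehyde 10 for the second partner) and comes back to the route at 15. Bromide 8 is oxidised with trimethylamine N-oxide in DMSO (Ganem oxidation) to (3R,6E)-8-[(tert-butyldiphenylsilyl)oxy]-3,7-dimethyloct-6-enal F1. Stork–Zhao olefination of this aldehyde ((iodomethyl)triphenylphosphonium iodide, NaN(SiMe3)2, THF/DMPU, −78 °C) gives the geometrically defined vinyl iodide tert-butyl{[(2E,6R,8Z)-9-iodo-2,6-dimethylnona-2,8-dien-1-yl]oxy}diphenylsilane F2. Separately, 10 is converted by boron-Wittig olefination (CH2(Bpin)2, lithium 2,2,6,6-tetramethylpiperidide, THF, −78 °C → rt) into 4,4,5,5-tetramethyl-2-[(1E,3E,5E)-hepta-1,3,5-trien-1-yl]-1,3,2-dioxaborolane F3. Suzuki–Miyaura coupling of the two (Pd(PPh3)4, K3PO4, THF/H2O, rt) proceeds with retention at both alkenyl partners and gives 15.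

Step 14 (intramolecular Diels–Alder reaction). The (Z)-diene is a sluggish diene, the Lewis acid may isomerise the tetraene, and the facial selectivity from the C6 methyl group is predicted, not proven. The fallback sets out from pentaenal 17 and comes back at 20, so that steps 15 and 16 are not needed. Aldol addition of the lithium enolate of S-tert-butyl thioacetate to 17 gives S-tert-butyl (4E,8R,10Z,12E,14E,16E)-3-hydroxy-4,8-dimethyloctadeca-4,10,12,14,16-pentaenethioate F4. Dess–Martin oxidation then gives S-tert-butyl (4E,8R,10Z,12E,14E,16E)-4,8-dimethyl-3-oxooctadeca-4,10,12,14,16-pentaenethioate F5. Its doubly activated enone dienophile should cyclise without any Lewis acid (toluene, BHT, 25–45 °C) through the same cis-fused transition state, directly to 20.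

Step 19 (ketoreductase dynamic kinetic resolution). No enzyme of the panel may combine syn-(2S,3R) selectivity with useful activity on the Boc-amino substrate. The fallback sets out from oxime 22 and comes back at 26. Reductive acetylation (Zn, AcOH, Ac2O) gives methyl 2-acetamido-3-oxobutanoate F6. Noyori hydrogenation with dynamic kinetic resolution (RuBr2[(R)-BINAP], H2 100 atm, CH2Cl2, 25 °C) gives the syn product methyl (2S,3R)-2-acetamido-3-hydroxybutanoate F7. Hydrolysis in 6 M HCl at reflux gives L-threonine hydrochloride F8, and esterification (SOCl2, MeOH, 0 °C → reflux) gives 26.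

Further compounds
F1 | step 11 | (3R,6E)-8-[(tert-butyldiphenylsilyl)oxy]-3,7-dimethyloct-6-enal | CC(C)(C)[Si](OC/C(C)=C/CC[C@@H](C)CC=O)(c1ccccc1)c1ccccc1
F2 | step 11 | tert-butyl{[(2E,6R,8Z)-9-iodo-2,6-dimethylnona-2,8-dien-1-yl]oxy}diphenylsilane | CC(C)(C)[Si](OC/C(C)=C/CC[C@@H](C)C/C=C\I)(c1ccccc1)c1ccccc1
F3 | step 11 | 4,4,5,5-tetramethyl-2-[(1E,3E,5E)-hepta-1,3,5-trien-1-yl]-1,3,2-dioxaborolane | C/C=C/C=C/C=C/B1OC(C)(C)C(C)(C)O1
F4 | step 14 | S-tert-butyl (4E,8R,10Z,12E,14E,16E)-3-hydroxy-4,8-dimethyloctadeca-4,10,12,14,16-pentaenethioate | CC(C)(C)SC(=O)CC(O)/C(C)=C/CC[C@@H](C)C/C=C\C=C\C=C\C=C\C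
F5 | step 14 | S-tert-butyl (4E,8R,10Z,12E,14E,16E)-4,8-dimethyl-3-oxooctadeca-4,10,12,14,16-pentaenethioate | CC(C)(C)SC(=O)CC(=O)/C(C)=C/CC[C@@H](C)C/C=C\C=C\C=C\C=C\C
F6 | step 19 | methyl 2-acetamido-3-oxobutanoate (racemic) | CC(=O)NC(C(C)=O)C(=O)OC
F7 | step 19 | methyl (2S,3R)-2-acetamido-3-hydroxybutanoate | C[C@@H](O)[C@H](NC(C)=O)C(=O)OC
F8 | step 19 | L-threonine hydrochloride | C[C@@H](O)[C@H]([NH3+])C(=O)O.[Cl-]
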